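**Retrosynthetic overview**
- The last bond made is the ester C–O bond between linoleic acid and the C20 allylic alcohol.
- The (2E,6E)-diene chain comes from two zirconium-catalysed methylaluminations of terminal alkynes: one trapped with formaldehyde, one with iodine followed by Negishi coupling with a homopropargylzinc reagent. This leads back to a ring-bearing butyne and, through it, to a ring-bearing acetate ester.
- The strategy rests on one feature of the 2,6,6-trimethylcyclohex-2-ene ring: the stereogenic CH (ring C1, next to the gem-dimethyl carbon C6) is bonded to the methyl-bearing vinyl carbon C2 and lies β to chain carbon C8. With C8 as an ester carbonyl, the C1–C2 ring bond becomes a conjugate-addition bond.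
- Key disconnection: ring bond C1–C2, opened to an acyclic enoate carrying an alkenyl pinacolboronate. A rhodium/(S)-BINAP ring closure forms the only ring and the only stereocentre in one step.
- The acyclic precursor comes from 2,2-dimethylpent-4-enal by olefination, hydroboration–oxidation, oxidation, iodoethylidenation and borylation.

Key step: step 6

Assumption: the facial sense of the BINAP–rhodium addition in the ring-closing mode is taken to be the same as in intermolecular additions to E-enoates. If the cyclised ester proves to be the (R)-enantiomer, (R)-BINAP is used instead and nothing else changes.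

**Route**

Step 1
Reactants: 1 2,2-dimethylpent-4-enal; 2 triethyl phosphonoacetate
Product: 3 ethyl (2E)-4,4-dimethylhepta-2,6-dienoate
Conditions: NaH, THF, 0 °C to rt
Reagents that add atoms: none
Why: Horner–Wadsworth–Emmons olefination of a non-enolisable α-quaternary aldehyde with a stabilised phosphonate anion should give the E-enoate almost exclusively.

Step 2
Reactants: 3 ethyl (2E)-4,4-dimethylhepta-2,6-dienoate
Product: 5 ethyl (2E)-7-hydroxy-4,4-dimethylhept-2-enoate, via alkylborane 4 (not isolated)
Conditions: 9-BBN, THF, 0 °C to rt; then H2O2, aq NaOAc, 0 °C to rt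
Reagents that add atoms: hydrogen peroxide, OO
Why: Anti-Markovnikov hydroboration–oxidation; 9-BBN should add to the monosubstituted terminal alkene far faster than to the electron-poor, neopentyl-flanked enoate, and the buffered oxidation spares the ester.

Step 3
Reactants: 5 ethyl (2E)-7-hydroxy-4,4-dimethylhept-2-enoate
Product: 6 ethyl (2E)-4,4-dimethyl-7-oxohept-2-enoate
Conditions: Dess–Martin periodinane, CH2Cl2, 0 °C to rt
Reagents that add atoms: none
Why: Dess–Martin oxidation of a primary alcohol stops at the aldehyde under near-neutral conditions that the enoate tolerates.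

Step 4
Reactants: 6 ethyl (2E)-4,4-dimethyl-7-oxohept-2-enoate
Product: 7 ethyl (2E,7Z)-8-iodo-4,4-dimethylnona-2,7-dienoate
Conditions: EtPPh3I, n-BuLi, THF, 0 °C; I2, −78 °C; NaN(SiMe3)2, −20 °C; then 6, −78 to −20 °C
Reagents that add atoms: ethyltriphenylphosphonium iodide, CC[P+](c1ccccc1)(c1ccccc1)c1ccccc1.[I-]; iodine, II
Why: Stork–Zhao-type Wittig olefination with the α-iodoethylidene ylide runs under kinetic control through the cis-oxaphosphetane and should place iodine cis to the chain (7Z); the aldehyde should react at low temperature far faster than the hindered enoate.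

Step 5
Reactants: 7 ethyl (2E,7Z)-8-iodo-4,4-dimethylnona-2,7-dienoate
Product: 8 ethyl (2E,7E)-4,4-dimethyl-8-(4,4,5,5-tetramethyl-1,3,2-dioxaborolan-2-yl)nona-2,7-dienoate
Conditions: B2pin2, PdCl2(PPh3)2 (3 mol%), PPh3, KOPh, toluene, 50 °C
Reagents that add atoms: bis(pinacolato)diboron, CC1(C)OB(OC1(C)C)B1OC(C)(C)C(C)(C)O1
Why: Miyaura borylation of an alkenyl iodide with zerovalent palladium retains alkene geometry, so boron ends up cis to the tether (7E by the sequence rule, carbon outranking boron); transmetalation at 50 °C should outpace Heck insertion into the hindered enoate.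

Step 6
Reactants: 8 ethyl (2E,7E)-4,4-dimethyl-8-(4,4,5,5-tetramethyl-1,3,2-dioxaborolan-2-yl)nona-2,7-dienoate
Product: 9 ethyl 2-[(1S)-2,6,6-trimethylcyclohex-2-en-1-yl]acetate
Conditions: [RhCl(C2H4)2]2 (2.5 mol%), (S)-BINAP (5.5 mol%), KOH (0.2 equiv), 1,4-dioxane/H2O 10:1, 0.05 M, 60 °C
Reagents that add atoms: none
Why: A hydroxo complex of monovalent rhodium bearing (S)-BINAP transmetalates the alkenyl pinacolboronate with retention, the alkenylrhodium inserts the tethered E-enoate so that the boron-bearing carbon C8 bonds to the β-carbon C3, and water protonates the oxa-π-allyl rhodium enolate, releasing 9 and regenerating the hydroxo complex. The closest known reaction type is the Hayashi–Miyaura asymmetric 1,4-addition of alkenylboron reagents to enoates, together with the cyclisation of alkenylrhodium species onto tethered Michael acceptors. The single ring closes in a 6-exo-trig mode, and because boron in 8 is cis to the tether the ring alkene lands at C2=C3 of the cyclohexene with its methyl group on C2. The new stereocentre (ring C1) is controlled by the ligand alone: (S)-BINAP exposes the α-si face of an E-enoate, which for this substrate corresponds to the (S)-configured centre. The step needs cyclisation to outrun protodeboronation and intermolecular addition; the gem-dimethyl group (Thorpe–Ingold effect), the short tether and moderate dilution should favour the intramolecular path despite the neopentyl character of the β-carbon.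

Step 7
Reactants: 9 ethyl 2-[(1S)-2,6,6-trimethylcyclohex-2-en-1-yl]acetate
Product: 10 2-[(1S)-2,6,6-trimethylcyclohex-2-en-1-yl]ethan-1-ol
Conditions: LiAlH4, THF, 0 °C
Reagents that add atoms: none
Why: Hydride reduction of the ester to the primary alcohol; the stereocentre is β to the carbonyl and cannot epimerise, and the trisubstituted alkene is inert.

Step 8
Reactants: 10 2-[(1S)-2,6,6-trimethylcyclohex-2-en-1-yl]ethan-1-ol
Product: 11 (6S)-6-(2-iodoethyl)-1,5,5-trimethylcyclohex-1-ene
Conditions: I2, PPh3, imidazole, CH2Cl2, 0 °C to rt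
Reagents that add atoms: iodine, II
Why: Appel-type iodination of a primary alcohol; imidazole buffering keeps the medium free of acid that could shift the ring alkene.

Step 9
Reactants: 11 (6S)-6-(2-iodoethyl)-1,5,5-trimethylcyclohex-1-ene
Product: 12 (6S)-6-(but-3-yn-1-yl)-1,5,5-trimethylcyclohex-1-ene
Conditions: HC≡CLi·H2NCH2CH2NH2, DMSO, rt
Reagents that add atoms: lithium acetylide–ethylenediamine complex, [Li+].[C-]#C.NCCN
Why: SN2 alkylation of lithium acetylide by a primary iodide in DMSO should give the terminal alkyne directly, with elimination only a minor pathway at an unbranched CH2–I.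

Step 10
Reactants: 12 (6S)-6-(but-3-yn-1-yl)-1,5,5-trimethylcyclohex-1-ene
Product: 14 (6S)-6-[(3E)-4-iodo-3-methylbut-3-en-1-yl]-1,5,5-trimethylcyclohex-1-ene, via alkenylalane 13 (not isolated)
Conditions: Me3Al, Cp2ZrCl2 (0.25 equiv), CH2Cl2, 0 °C to rt; then I2, THF, −30 to 0 °C
Reagents that add atoms: trimethylaluminium, C[Al](C)C; iodine, II
Why: Zirconium-catalysed methylalumination (Negishi carboalumination) adds methyl and aluminium syn across the terminal alkyne with aluminium on the terminal carbon, and iodinolysis with retention should give the E-iodide.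

Step 11
Reactants: 14 (6S)-6-[(3E)-4-iodo-3-methylbut-3-en-1-yl]-1,5,5-trimethylcyclohex-1-ene; 15 4-bromo-1-(trimethylsilyl)but-1-yne
Product: 17 trimethyl{(5E)-6-methyl-8-[(1S)-2,6,6-trimethylcyclohex-2-en-1-yl]oct-5-en-1-yn-1-yl}silane, via homopropargylzinc bromide 16 (not isolated)
Conditions: 15, Zn dust, LiCl, THF, 50 °C; then 14, PdCl2(dppf) (3 mol%), THF, rt to 40 °C
Reagents that add atoms: none
Why: Negishi coupling of a primary alkylzinc with an alkenyl iodide retains the E geometry; the bidentate ligand disfavours β-hydride elimination and the silyl cap removes the acidic alkyne C–H.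

Step 12
Reactants: 17 trimethyl{(5E)-6-methyl-8-[(1S)-2,6,6-trimethylcyclohex-2-en-1-yl]oct-5-en-1-yn-1-yl}silane
Product: 18 (6S)-1,5,5-trimethyl-6-[(3E)-3-methyloct-3-en-7-yn-1-yl]cyclohex-1-ene
Conditions: K2CO3, MeOH/THF, rt
Reagents that add atoms: none
Why: Carbonate-mediated methanolysis of the alkynyl C–Si bond; nothing else in the molecule is base-sensitive.

Step 13
Reactants: 18 (6S)-1,5,5-trimethyl-6-[(3E)-3-methyloct-3-en-7-yn-1-yl]cyclohex-1-ene
Product: 21 (2E,6E)-3,7-dimethyl-9-[(1S)-2,6,6-trimethylcyclohex-2-en-1-yl]nona-2,6-dien-1-ol, via alkenylalane 19 (not isolated), via lithium alanate 20 (not isolated)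
Conditions: Me3Al, Cp2ZrCl2 (0.25 equiv), CH2Cl2, rt; then n-BuLi, THF, −30 °C; (CH2O)n, −30 °C to rt
Reagents that add atoms: trimethylaluminium, C[Al](C)C; paraformaldehyde (as formaldehyde), C=O
Why: A second syn methylalumination (Negishi carboalumination) sets the 2E alkene, and the more nucleophilic alanate formed with n-BuLi should add to formaldehyde with retention to give the allylic alcohol.

Step 14
Reactants: 21 (2E,6E)-3,7-dimethyl-9-[(1S)-2,6,6-trimethylcyclohex-2-en-1-yl]nona-2,6-dien-1-ol; 22 linoleic acid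
Product: 23 (2E,6E)-3,7-dimethyl-9-[(1S)-2,6,6-trimethylcyclohex-2-en-1-yl]nona-2,6-dien-1-yl (9Z,12Z)-octadeca-9,12-dienoate
Conditions: DCC, DMAP (cat.), CH2Cl2, 0 °C to rt
Reagents that add atoms: none
Why: Steglich esterification under neutral conditions that leave the skipped Z,Z-diene, the trisubstituted alkenes and the allylic C–O bond untouched.

**Compound list**
1 | 2,2-dimethylpent-4-enal | C=CCC(C)(C)C=O | starting material
2 | triethyl phosphonoacetate | CCOC(=O)CP(=O)(OCC)OCC | starting material
3 | ethyl (2E)-4,4-dimethylhepta-2,6-dienoate | CCOC(=O)/C=C/C(C)(C)CC=C | intermediate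
4 | ethyl (2E)-7-(9-borabicyclo[3.3.1]nonan-9-yl)-4,4-dimethylhept-2-enoate | CCOC(=O)/C=C/C(C)(C)CCCB1C2CCCC1CCC2 | intermediate (not isolated)
5 | ethyl (2E)-7-hydroxy-4,4-dimethylhept-2-enoate | CCOC(=O)/C=C/C(C)(C)CCCO | intermediate
6 | ethyl (2E)-4,4-dimethyl-7-oxohept-2-enoate | CCOC(=O)/C=C/C(C)(C)CCC=O | intermediate
7 | ethyl (2E,7Z)-8-iodo-4,4-dimethylnona-2,7-dienoate | CCOC(=O)/C=C/C(C)(C)CC/C=C(/C)I | intermediate
8 | ethyl (2E,7E)-4,4-dimethyl-8-(4,4,5,5-tetramethyl-1,3,2-dioxaborolan-2-yl)nona-2,7-dienoate | CCOC(=O)/C=C/C(C)(C)CC/C=C(/C)B1OC(C)(C)C(C)(C)O1 | intermediate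
9 | ethyl 2-[(1S)-2,6,6-trimethylcyclohex-2-en-1-yl]acetate | CCOC(=O)C[C@@H]1C(C)=CCCC1(C)C | intermediate
10 | 2-[(1S)-2,6,6-trimethylcyclohex-2-en-1-yl]ethan-1-ol | OCC[C@@H]1C(C)=CCCC1(C)C | intermediate
11 | (6S)-6-(2-iodoethyl)-1,5,5-trimethylcyclohex-1-ene | ICC[C@@H]1C(C)=CCCC1(C)C | intermediate
12 | (6S)-6-(but-3-yn-1-yl)-1,5,5-trimethylcyclohex-1-ene | C#CCC[C@@H]1C(C)=CCCC1(C)C | intermediate
13 | dimethyl{(1E)-2-methyl-4-[(1S)-2,6,6-trimethylcyclohex-2-en-1-yl]but-1-en-1-yl}alumane | C[Al](C)/C=C(\C)CC[C@@H]1C(C)=CCCC1(C)C | intermediate (not isolated)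
14 | (6S)-6-[(3E)-4-iodo-3-methylbut-3-en-1-yl]-1,5,5-trimethylcyclohex-1-ene | I/C=C(\C)CC[C@@H]1C(C)=CCCC1(C)C | intermediate
15 | 4-bromo-1-(trimethylsilyl)but-1-yne | C[Si](C)(C)C#CCCBr | starting material
16 | bromo[4-(trimethylsilyl)but-3-yn-1-yl]zinc | C[Si](C)(C)C#CCC[Zn]Br | intermediate (not isolated)
17 | trimethyl{(5E)-6-methyl-8-[(1S)-2,6,6-trimethylcyclohex-2-en-1-yl]oct-5-en-1-yn-1-yl}silane | C[Si](C)(C)C#CCC/C=C(\C)CC[C@@H]1C(C)=CCCC1(C)C | intermediate
18 | (6S)-1,5,5-trimethyl-6-[(3E)-3-methyloct-3-en-7-yn-1-yl]cyclohex-1-ene | C#CCC/C=C(\C)CC[C@@H]1C(C)=CCCC1(C)C | intermediate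
19 | dimethyl{(1E,5E)-2,6-dimethyl-8-[(1S)-2,6,6-trimethylcyclohex-2-en-1-yl]octa-1,5-dien-1-yl}alumane | C[Al](C)/C=C(\C)CC/C=C(\C)CC[C@@H]1C(C)=CCCC1(C)C | intermediate (not isolated)
20 | lithium butyl(dimethyl){(1E,5E)-2,6-dimethyl-8-[(1S)-2,6,6-trimethylcyclohex-2-en-1-yl]octa-1,5-dien-1-yl}aluminate | [Li+].CCCC[Al-](C)(C)/C=C(\C)CC/C=C(\C)CC[C@@H]1C(C)=CCCC1(C)C | intermediate (not isolated)
21 | (2E,6E)-3,7-dimethyl-9-[(1S)-2,6,6-trimethylcyclohex-2-en-1-yl]nona-2,6-dien-1-ol | OC/C=C(\C)CC/C=C(\C)CC[C@@H]1C(C)=CCCC1(C)C | intermediate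
22 | linoleic acid, (9Z,12Z)-octadeca-9,12-dienoic acid | CCCCC/C=C\C/C=C\CCCCCCCC(=O)O | starting material
23 | (2E,6E)-3,7-dimethyl-9-[(1S)-2,6,6-trimethylcyclohex-2-en-1-yl]nona-2,6-dien-1-yl (9Z,12Z)-octadeca-9,12-dienoate | CCCCC/C=C\C/C=C\CCCCCCCC(=O)OC/C=C(\C)CC/C=C(\C)CC[C@@H]1C(C)=CCCC1(C)C | target

**Step count**
Total steps: 14. Longest linear sequence: 14 steps, from 2,2-dimethylpent-4-enal (1) to 23.

**Steps most likely to fail, with fallbacks**

Step 6. Protonolysis of the alkenyl–rhodium bond may outrun insertion into the neopentyl-flanked enoate, or the ligand may discriminate the enoate faces poorly in the ring-closing mode. The fallback sets out from aldehyde 6 and returns at ester 9. It makes the stereocentre by reagent-controlled ketone reduction and sigmatropic chirality transfer instead of conjugate addition.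
- EtMgBr (THF, −78 °C) should add to the aldehyde of 6 only, giving ethyl (2E)-7-hydroxy-4,4-dimethylnon-2-enoate F1.
- Dess–Martin oxidation gives ethyl (2E)-4,4-dimethyl-7-oxonon-2-enoate F2.
- Ozonolysis (O3, CH2Cl2, −78 °C; Me2S) cleaves the enoate alkene to 2,2-dimethyl-5-oxoheptanal F3.
- Intramolecular aldol condensation (KOH, MeOH) of the ethyl ketone onto the non-enolisable aldehyde gives 2,4,4-trimethylcyclohex-2-en-1-one F4.
- Corey–Bakshi–Shibata reduction with (S)-2-methyl-CBS-oxazaborolidine and BH3·SMe2 should give (1R)-2,4,4-trimethylcyclohex-2-en-1-ol F5, the methyl-bearing alkenyl arm acting as the large group.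
- Johnson–Claisen rearrangement (MeC(OEt)3, cat. EtCO2H, 140 °C) delivers the acetate arm suprafacially to the ring carbon next to the gem-dimethyl group. This translates the (1R)-carbinol into the (1S)-centre of 9.

Step 4. Incomplete iodination or proton exchange of the ylide may give the non-iodinated alkene, and the kinetic cis-selectivity of the olefination may erode. The fallback sets out from aldehyde 6 and returns at boronate 8.
- Dibromo-olefination (CBr4, PPh3, CH2Cl2, 0 °C) gives ethyl (2E)-8,8-dibromo-4,4-dimethylocta-2,7-dienoate F6.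
- Palladium-catalysed trans-selective monomethylation (Me2Zn, PdCl2(DPEphos), THF, 0 °C) replaces only the bromine trans to the chain and gives ethyl (2E,7Z)-8-bromo-4,4-dimethylnona-2,7-dienoate F7.
- Miyaura borylation of this bromide under the conditions of step 5 then gives 8 with boron cis to the tether.

Step 11. Zinc insertion into the homopropargyl bromide may be slow or incomplete, and the alkyl–alkenyl coupling may suffer β-hydride elimination or homocoupling. The fallback sets out from alkyne 12 and returns at silyl enyne 17. It builds the chain by epoxide opening and SN2 alkynylation instead of cross-coupling.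
- Methylalumination of 12 as in step 10, conversion to the alanate with n-BuLi and opening of ethylene oxide should give (3E)-4-methyl-6-[(1S)-2,6,6-trimethylcyclohex-2-en-1-yl]hex-3-en-1-ol F8.
- Tf2O/pyridine (CH2Cl2, −78 °C) gives (3E)-4-methyl-6-[(1S)-2,6,6-trimethylcyclohex-2-en-1-yl]hex-3-en-1-yl trifluoromethanesulfonate F9, used at once.
- Displacement with LiC≡CSiMe3 (THF/DMPU, −78 °C) gives 17.

**Further compounds**
F1 | step 6 | ethyl (2E)-7-hydroxy-4,4-dimethylnon-2-enoate | CCOC(=O)/C=C/C(C)(C)CCC(O)CC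
F2 | step 6 | ethyl (2E)-4,4-dimethyl-7-oxonon-2-enoate | CCOC(=O)/C=C/C(C)(C)CCC(=O)CC
F3 | step 6 | 2,2-dimethyl-5-oxoheptanal | CCC(=O)CCC(C)(C)C=O
F4 | step 6 | 2,4,4-trimethylcyclohex-2-en-1-one | CC1=CC(C)(C)CCC1=O
F5 | step 6 | (1R)-2,4,4-trimethylcyclohex-2-en-1-ol | CC1=CC(C)(C)CC[C@H]1O
F6 | step 4 | ethyl (2E)-8,8-dibromo-4,4-dimethylocta-2,7-dienoate | CCOC(=O)/C=C/C(C)(C)CCC=C(Br)Br
F7 | step 4 | ethyl (2E,7Z)-8-bromo-4,4-dimethylnona-2,7-dienoate | CCOC(=O)/C=C/C(C)(C)CC/C=C(/C)Br
F8 | step 11 | (3E)-4-methyl-6-[(1S)-2,6,6-trimethylcyclohex-2-en-1-yl]hex-3-en-1-ol | OCC/C=C(\C)CC[C@@H]1C(C)=CCCC1(C)C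
F9 | step 11 | (3E)-4-methyl-6-[(1S)-2,6,6-trimethylcyclohex-2-en-1-yl]hex-3-en-1-yl trifluoromethanesulfonate | O=S(=O)(OCC/C=C(\C)CC[C@@H]1C(C)=CCCC1(C)C)C(F)(F)F
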